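## Retrosynthetic overview

1. The last step is a fluoride unmasking of a fully silyl-protected 2,4-dialkoxypyridine N-oxide. The C2'=C3' alkene of the trienone comes from an aldol condensation of a 3-acetylpyridine N-oxide with a (6R,8S)-dienal.
2. Key disconnection: the C8'–C9' bond of the side chain, formed by a nickel-catalysed, radical, enantioconvergent coupling of a racemic dienylic halide with the zinc reagent of (S)-1-bromo-2-methylbutane. The catalyst sets C8'; C10' is bought.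
3. The racemic halide comes from radical allylic bromination of a dienyl Weinreb amide built from (E)-2-methylpent-2-enal and N-methoxy-N-methylacetamide.
4. Core: 2,4-difluoropyridine → bis[2-(trimethylsilyl)ethyl] ether → C5 bromide → lithium exchange and addition to a 4-silyloxycyclohexanone (ring oxygens cis) → C3 lithiation and acetylation → N-oxide.
5. Rings: none is built. Pyridine and cyclohexane are bought and joined in step 7; the pyridine becomes the 1-hydroxy-2-pyridone only in step 11.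

Assumption: commercial 4-(tert-butyldimethylsilyloxy)cyclohexan-1-one is counted as 4-hydroxycyclohexanone (eight non-hydrogen atoms) carrying a protecting group.

## Route

Step 1
Reactants: 1 (E)-2-methylpent-2-enal; 2 N-methoxy-N-methylacetamide
Product: 6 (2E,4E)-N-methoxy-N,4-dimethylhepta-2,4-dienamide, via lithium amide enolate 3 (not isolated), via lithium aldolate 4 (not isolated), via aldol mesylate 5 (not isolated)
Conditions: LiN(iPr)2, THF, −78 °C; 1, −78 °C; MsCl, −78 → 0 °C; DBU, 23 °C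
Reagents that add atoms: none
Why: Aldol condensation: the amide enolate adds 1,2 to the enal at −78 °C, and mesylation followed by E1cB elimination gives the thermodynamically favoured (2E)-alkene while the (4E)-alkene of 1 is carried through unchanged.

Step 2
Reactants: 6 (2E,4E)-N-methoxy-N,4-dimethylhepta-2,4-dienamide
Product: 7 racemic (2E,4E)-6-bromo-N-methoxy-N,4-dimethylhepta-2,4-dienamide
Conditions: NBS (1.05 equiv), AIBN (5 mol %), PhCF3, 80 °C; used at once
Reagents that add atoms: N-bromosuccinimide, O=C1CCC(=O)N1Br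
Why: Wohl–Ziegler radical allylic bromination: the C6–H gives a secondary radical delocalised over the diene and the amide carbonyl, and bromine returns to the terminus that keeps the dienamide conjugated (as in the known bromination of sorbates); the new centre is racemic, which step 3 tolerates.

Step 3
Reactants: 7 racemic (2E,4E)-6-bromo-N-methoxy-N,4-dimethylhepta-2,4-dienamide; 8 (S)-1-bromo-2-methylbutane
Product: 11 (2E,4E,6R,8S)-N-methoxy-N,4,6,8-tetramethyldeca-2,4-dienamide, via alkylzinc bromide 9 (not isolated), via allylic chloride 10 (not isolated)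
Conditions: 8, Zn, I2 (5 mol %), DMA, 70 °C; separately 7, LiCl (4 equiv), DMA/DMF 1:1, 0 °C; then NiCl2·MeOCH2CH2OMe (5 mol %), 2,6-bis[(4S)-4-(2-phenylethyl)-4,5-dihydrooxazol-2-yl]pyridine (5.5 mol %), 9 (1.6 equiv), −10 °C, 24 h
Reagents that add atoms: none
Why: Proposed new method: monovalent nickel abstracts the halogen of 10 to give a planar, amide-conjugated pentadienyl radical that erases the configuration at C6; the chiral alkylnickel complex captures it and reductive elimination at the terminus remote from the carbonyl (secondary carbon, conjugation kept) forms C6–C7 and sets 6R under ligand control, while C8 comes unchanged from 8; the closest known reaction type is the nickel/Pybox asymmetric Negishi coupling of racemic secondary allylic chlorides (carbonyl-conjugated ones included) with alkylzinc halides, extended here by one vinylogous unit; the sense of induction is checked on the first run and the antipodal ligand is used if it gives 6S.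

Step 4
Reactants: 11 (2E,4E,6R,8S)-N-methoxy-N,4,6,8-tetramethyldeca-2,4-dienamide
Product: 13 (2E,4E,6R,8S)-4,6,8-trimethyldeca-2,4-dienal, via aluminium hemiaminal 12 (not isolated)
Conditions: iBu2AlH (1.3 equiv), THF, −78 °C; aq. potassium sodium tartrate
Reagents that add atoms: none
Why: Weinreb amide reduction: the chelated hemiaminal 12 survives until work-up so the hydride stops at the aldehyde, and no stereocentre is alpha to the carbonyl.

Step 5
Reactants: 14 2,4-difluoropyridine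
Product: 16 2,4-bis[2-(trimethylsilyl)ethoxy]pyridine, via monoether 15 (not isolated)
Conditions: Me3SiCH2CH2OH (2.3 equiv), NaH (2.4 equiv), THF, 0 → 60 °C
Reagents that add atoms: 2-(trimethylsilyl)ethanol, C[Si](C)(C)CCO
Why: Twofold nucleophilic aromatic substitution (SNAr): the alkoxide displaces fluoride first at C4, then at C2.

Step 6
Reactants: 16 2,4-bis[2-(trimethylsilyl)ethoxy]pyridine
Product: 17 5-bromo-2,4-bis[2-(trimethylsilyl)ethoxy]pyridine
Conditions: NBS (1.05 equiv), MeCN, 0 → 23 °C, dark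
Reagents that add atoms: N-bromosuccinimide, O=C1CCC(=O)N1Br
Why: Electrophilic aromatic bromination at C5, which is para to the 2-alkoxy group, ortho to the 4-alkoxy group and less hindered than C3.

Step 7
Reactants: 17 5-bromo-2,4-bis[2-(trimethylsilyl)ethoxy]pyridine; 18 4-(tert-butyldimethylsilyloxy)cyclohexan-1-one
Product: 21 5-[cis-4-(tert-butyldimethylsilyloxy)-1-(triethylsilyloxy)cyclohexyl]-2,4-bis[2-(trimethylsilyl)ethoxy]pyridine (the two ring oxygens cis), via aryllithium 19 (not isolated), via lithium alkoxide 20 (not isolated)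
Conditions: n-BuLi (1.05 equiv), THF, −78 °C; 18, −78 °C; Et3SiOTf (1.5 equiv), −78 → 0 °C; chromatography
Reagents that add atoms: triethylsilyl trifluoromethanesulfonate, CC[Si](CC)(CC)OS(=O)(=O)C(F)(F)F
Why: Bromine–lithium exchange and 1,2-addition: the ortho-alkoxy aryllithium attacks the chair with equatorial silyloxy group from the equatorial side, giving aryl equatorial and the tertiary oxygen axial, i.e. cis to the C4 oxygen (about 4:1 expected, minor isomer removed); the alkoxide is capped in the flask as its triethylsilyl ether.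

Step 8
Reactants: 21 (as above); 2 N-methoxy-N-methylacetamide
Product: 24 1-{5-[cis-4-(tert-butyldimethylsilyloxy)-1-(triethylsilyloxy)cyclohexyl]-2,4-bis[2-(trimethylsilyl)ethoxy]pyridin-3-yl}ethan-1-one, via 3-lithiopyridine 22 (not isolated), via lithium hemiaminal 23 (not isolated)
Conditions: n-BuLi (1.3 equiv), THF, −78 → −20 °C; 2, −78 → 0 °C; sat. aq. NH4Cl
Reagents that add atoms: none
Why: Directed ortho-metalation at C3, flanked by two alkoxy groups, then acylation with the Weinreb amide, whose chelated adduct 23 prevents over-addition.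

Step 9
Reactants: 24 (as above)
Product: 25 3-acetyl-5-[cis-4-(tert-butyldimethylsilyloxy)-1-(triethylsilyloxy)cyclohexyl]-2,4-bis[2-(trimethylsilyl)ethoxy]pyridine 1-oxide
Conditions: mCPBA (1.5 equiv), CH2Cl2, 0 → 23 °C; aq. Na2S2O3/NaHCO3 wash
Reagents that add atoms: 3-chloroperoxybenzoic acid, OOC(=O)c1cccc(Cl)c1
Why: Pyridine N-oxidation by the peracid, done before any alkene is present; the acetyl group, twisted between two ortho-alkoxy groups, is slow in Baeyer–Villiger oxidation.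

Step 10
Reactants: 25 (as above); 13 (2E,4E,6R,8S)-4,6,8-trimethyldeca-2,4-dienal
Product: 29 (2E,4E,6E,8R,10S)-1-{5-[cis-4-(tert-butyldimethylsilyloxy)-1-(triethylsilyloxy)cyclohexyl]-1-oxido-2,4-bis[2-(trimethylsilyl)ethoxy]pyridin-1-ium-3-yl}-6,8,10-trimethyldodeca-2,4,6-trien-1-one, via lithium ketone enolate 26 (not isolated), via lithium aldolate 27 (not isolated), via aldol acetate 28 (not isolated)
Conditions: LiN(SiMe3)2 (1.1 equiv), THF, −78 °C; 13, −78 °C; Ac2O, −78 → 0 °C; DBU, 23 °C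
Reagents that add atoms: none
Why: Aldol condensation: the kinetic methyl ketone enolate adds 1,2 to the dienal, and E1cB loss of acetate gives the (2E)-enone; Ac2O is used instead of a sulfonyl chloride so the N-oxide is not activated, and the remote stereocentres are untouched.

Step 11
Reactants: 29 (as above)
Product: 30 militarinone A, 1,4-dihydroxy-5-(cis-1,4-dihydroxycyclohexyl)-3-[(2E,4E,6E,8R,10S)-6,8,10-trimethyldodeca-2,4,6-trienoyl]pyridin-2(1H)-one
Conditions: Bu4NF (8 equiv), THF, 0 → 40 °C; AcOH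
Reagents that add atoms: none
Why: Fluoride-induced global deprotection: both silyl ethers are cleaved and both 2-(trimethylsilyl)ethyl ethers fragment to ethene and Me3SiF, releasing the 4-hydroxyl and the 2-oxido N-oxide, which on protonation is the 1-hydroxy-2-pyridone; no acid strong enough to ionise the tertiary carbinol is used.

## Compound list

1 | (E)-2-methylpent-2-enal | CC/C=C(C)/C=O | starting material
2 | N-methoxy-N-methylacetamide | CC(=O)N(C)OC | starting material
3 | lithium 1-[methoxy(methyl)amino]ethen-1-olate | C=C(O[Li])N(C)OC | intermediate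
4 | lithium (4E)-1-[methoxy(methyl)amino]-4-methyl-1-oxohept-4-en-3-olate (racemic) | CC/C=C(C)/C(O[Li])CC(=O)N(C)OC | intermediate
5 | (4E)-1-[methoxy(methyl)amino]-4-methyl-1-oxohept-4-en-3-yl methanesulfonate (racemic) | CC/C=C(C)/C(OS(C)(=O)=O)CC(=O)N(C)OC | intermediate
6 | (2E,4E)-N-methoxy-N,4-dimethylhepta-2,4-dienamide | CC/C=C(C)/C=C/C(=O)N(C)OC | intermediate
7 | racemic (2E,4E)-6-bromo-N-methoxy-N,4-dimethylhepta-2,4-dienamide | CC(Br)/C=C(C)/C=C/C(=O)N(C)OC | intermediate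
8 | (S)-1-bromo-2-methylbutane | CC[C@H](C)CBr | starting material
9 | [(S)-2-methylbutyl]zinc bromide | CC[C@H](C)C[Zn]Br | intermediate
10 | racemic (2E,4E)-6-chloro-N-methoxy-N,4-dimethylhepta-2,4-dienamide | CC(Cl)/C=C(C)/C=C/C(=O)N(C)OC | intermediate
11 | (2E,4E,6R,8S)-N-methoxy-N,4,6,8-tetramethyldeca-2,4-dienamide | CC[C@H](C)C[C@@H](C)/C=C(C)/C=C/C(=O)N(C)OC | intermediate
12 | (2E,4E,6R,8S)-1-[(diisobutylalumanyl)oxy]-N-methoxy-N,4,6,8-tetramethyldeca-2,4-dien-1-amine | CC[C@H](C)C[C@@H](C)/C=C(C)/C=C/C(O[Al](CC(C)C)CC(C)C)N(C)OC | intermediate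
13 | (2E,4E,6R,8S)-4,6,8-trimethyldeca-2,4-dienal | CC[C@H](C)C[C@@H](C)/C=C(C)/C=C/C=O | intermediate
14 | 2,4-difluoropyridine | Fc1ccnc(F)c1 | starting material
15 | 2-fluoro-4-[2-(trimethylsilyl)ethoxy]pyridine | C[Si](C)(C)CCOc1ccnc(F)c1 | intermediate
16 | 2,4-bis[2-(trimethylsilyl)ethoxy]pyridine | C[Si](C)(C)CCOc1ccnc(OCC[Si](C)(C)C)c1 | intermediate
17 | 5-bromo-2,4-bis[2-(trimethylsilyl)ethoxy]pyridine | C[Si](C)(C)CCOc1cc(OCC[Si](C)(C)C)ncc1Br | intermediate
18 | 4-(tert-butyldimethylsilyloxy)cyclohexan-1-one | O=C1CCC(CC1)O[Si](C)(C)C(C)(C)C | starting material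
19 | {4,6-bis[2-(trimethylsilyl)ethoxy]pyridin-3-yl}lithium | C[Si](C)(C)CCOc1cc(OCC[Si](C)(C)C)ncc1[Li] | intermediate
20 | lithium cis-1-{4,6-bis[2-(trimethylsilyl)ethoxy]pyridin-3-yl}-4-(tert-butyldimethylsilyloxy)cyclohexan-1-olate | C[Si](C)(C)CCOc1cc(OCC[Si](C)(C)C)ncc1[C@]1(O[Li])CC[C@@H](O[Si](C)(C)C(C)(C)C)CC1 | intermediate
21 | 5-[cis-4-(tert-butyldimethylsilyloxy)-1-(triethylsilyloxy)cyclohexyl]-2,4-bis[2-(trimethylsilyl)ethoxy]pyridine | C[Si](C)(C)CCOc1cc(OCC[Si](C)(C)C)ncc1[C@]1(O[Si](CC)(CC)CC)CC[C@@H](O[Si](C)(C)C(C)(C)C)CC1 | intermediate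
22 | 3-lithio derivative of 21 | C[Si](C)(C)CCOc1c([Li])c(OCC[Si](C)(C)C)ncc1[C@]1(O[Si](CC)(CC)CC)CC[C@@H](O[Si](C)(C)C(C)(C)C)CC1 | intermediate
23 | lithium 1-{5-[cis-4-(tert-butyldimethylsilyloxy)-1-(triethylsilyloxy)cyclohexyl]-2,4-bis[2-(trimethylsilyl)ethoxy]pyridin-3-yl}-1-[methoxy(methyl)amino]ethan-1-olate | CC(O[Li])(N(C)OC)c1c(OCC[Si](C)(C)C)ncc(c1OCC[Si](C)(C)C)[C@]1(O[Si](CC)(CC)CC)CC[C@@H](O[Si](C)(C)C(C)(C)C)CC1 | intermediate
24 | 1-{5-[cis-4-(tert-butyldimethylsilyloxy)-1-(triethylsilyloxy)cyclohexyl]-2,4-bis[2-(trimethylsilyl)ethoxy]pyridin-3-yl}ethan-1-one | CC(=O)c1c(OCC[Si](C)(C)C)ncc(c1OCC[Si](C)(C)C)[C@]1(O[Si](CC)(CC)CC)CC[C@@H](O[Si](C)(C)C(C)(C)C)CC1 | intermediate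
25 | 1-oxide of 24 | CC(=O)c1c(OCC[Si](C)(C)C)[n+]([O-])cc(c1OCC[Si](C)(C)C)[C@]1(O[Si](CC)(CC)CC)CC[C@@H](O[Si](C)(C)C(C)(C)C)CC1 | intermediate
26 | lithium enolate of 25 | C=C(O[Li])c1c(OCC[Si](C)(C)C)[n+]([O-])cc(c1OCC[Si](C)(C)C)[C@]1(O[Si](CC)(CC)CC)CC[C@@H](O[Si](C)(C)C(C)(C)C)CC1 | intermediate
27 | lithium aldolate of 26 with 13 (carbinol epimers) | CC[C@H](C)C[C@@H](C)/C=C(C)/C=C/C(O[Li])CC(=O)c1c(OCC[Si](C)(C)C)[n+]([O-])cc(c1OCC[Si](C)(C)C)[C@]1(O[Si](CC)(CC)CC)CC[C@@H](O[Si](C)(C)C(C)(C)C)CC1 | intermediate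
28 | acetate of aldol 27 | CC[C@H](C)C[C@@H](C)/C=C(C)/C=C/C(OC(C)=O)CC(=O)c1c(OCC[Si](C)(C)C)[n+]([O-])cc(c1OCC[Si](C)(C)C)[C@]1(O[Si](CC)(CC)CC)CC[C@@H](O[Si](C)(C)C(C)(C)C)CC1 | intermediate
29 | (2E,4E,6E,8R,10S)-1-{5-[cis-4-(tert-butyldimethylsilyloxy)-1-(triethylsilyloxy)cyclohexyl]-1-oxido-2,4-bis[2-(trimethylsilyl)ethoxy]pyridin-1-ium-3-yl}-6,8,10-trimethyldodeca-2,4,6-trien-1-one | CC[C@H](C)C[C@@H](C)/C=C(C)/C=C/C=C/C(=O)c1c(OCC[Si](C)(C)C)[n+]([O-])cc(c1OCC[Si](C)(C)C)[C@]1(O[Si](CC)(CC)CC)CC[C@@H](O[Si](C)(C)C(C)(C)C)CC1 | intermediate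
30 | militarinone A (ring hydroxyls cis; 8R,10S; all-E) | CC[C@H](C)C[C@@H](C)/C=C(C)/C=C/C=C/C(=O)c1c(O)c([C@]2(O)CC[C@@H](O)CC2)cn(O)c1=O | target

## Step count and risks

Total steps: 11. Longest linear sequence: 7 (steps 5 to 11, from 14).

**Most likely to fail, 1: step 3** (regiochemistry along the pentadienyl radical, alkene geometry, control at C6). Fallback: the same radical coupling is moved to a gamma-halo-alpha,beta-unsaturated amide, the substrate class closest to precedent, and the diene is completed afterwards. It sets out from 8 (through its zinc reagent 9) and commercial (E)-2-methylpent-2-enoic acid (eight non-hydrogen atoms), and comes back at 11. Amide formation with MeNHOMe·HCl (N-(3-dimethylaminopropyl)-N'-ethylcarbodiimide hydrochloride, 4-dimethylaminopyridine, CH2Cl2) gives (E)-N-methoxy-N,2-dimethylpent-2-enamide F1. NBS and AIBN (PhCF3, 80 °C) give racemic (E)-4-bromo-N-methoxy-N,2-dimethylpent-2-enamide F2. LiCl in DMA/DMF turns it in the flask into racemic (E)-4-chloro-N-methoxy-N,2-dimethylpent-2-enamide F3, which is coupled with 9 under the nickel conditions of step 3 to (2E,4R,6S)-N-methoxy-N,2,4,6-tetramethyloct-2-enamide F4. iBu2AlH (THF, −78 °C) reduces it through (2E,4R,6S)-1-[(diisobutylalumanyl)oxy]-N-methoxy-N,2,4,6-tetramethyloct-2-en-1-amine F5 to (2E,4R,6S)-2,4,6-trimethyloct-2-enal F6. Enolate 3 adds to F6 as in step 1 to give lithium (4E,6R,8S)-1-[methoxy(methyl)amino]-4,6,8-trimethyl-1-oxodec-4-en-3-olate F7, and its mesylate (4E,6R,8S)-1-[methoxy(methyl)amino]-4,6,8-trimethyl-1-oxodec-4-en-3-yl methanesulfonate F8 eliminates with DBU to give 11.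

**Most likely to fail, 2: step 2** (attack at the C4 methyl group, allylic transposition, loss of HBr from 7). Fallback: the halogen is brought in by an ionic gamma-halogenation before the chain is extended. It sets out from 1 and comes back at 10. Me3SiCl, NaI and Et3N (MeCN) give the silyl dienol ether (3E)-2-methyl-1-(trimethylsilyloxy)penta-1,3-diene F9. N-Chlorosuccinimide (THF, −78 → 0 °C) chlorinates its gamma carbon to give racemic (E)-4-chloro-2-methylpent-2-enal F10. Enolate 3 adds to F10 (THF, −78 °C) to give lithium (4E)-6-chloro-1-[methoxy(methyl)amino]-4-methyl-1-oxohept-4-en-3-olate F11. Mesylation to (4E)-6-chloro-1-[methoxy(methyl)amino]-4-methyl-1-oxohept-4-en-3-yl methanesulfonate F12 and elimination with Et3N give 10, now isolated, which enters step 3 without the LiCl exchange.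

**Most likely to fail, 3: step 7** (low cis:trans ratio in the aryllithium addition). Fallback: the secondary carbinol is set afterwards by hydride reduction of a 4-aryl-4-silyloxycyclohexanone. It sets out from 17 (through 19) and comes back at 21. Addition of 19 to 1,4-dioxaspiro[4.5]decan-8-one (cyclohexane-1,4-dione as its mono-ketal) gives lithium 8-{4,6-bis[2-(trimethylsilyl)ethoxy]pyridin-3-yl}-1,4-dioxaspiro[4.5]decan-8-olate F13, which Et3SiOTf caps as 5-[8-(triethylsilyloxy)-1,4-dioxaspiro[4.5]decan-8-yl]-2,4-bis[2-(trimethylsilyl)ethoxy]pyridine F14. Pyridinium p-toluenesulfonate in wet acetone (50 °C) frees 4-{4,6-bis[2-(trimethylsilyl)ethoxy]pyridin-3-yl}-4-(triethylsilyloxy)cyclohexan-1-one F15. NaBH4 (MeOH, −40 °C) delivers hydride axially to the chair with equatorial aryl group and gives the equatorial alcohol, cis-4-{4,6-bis[2-(trimethylsilyl)ethoxy]pyridin-3-yl}-4-(triethylsilyloxy)cyclohexan-1-ol F16 (oxygens cis). t-BuMe2SiCl and imidazole (DMF) then give 21.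

## Further compounds

F1 | step 3 | (E)-N-methoxy-N,2-dimethylpent-2-enamide | CC/C=C(C)/C(=O)N(C)OC
F2 | step 3 | racemic (E)-4-bromo-N-methoxy-N,2-dimethylpent-2-enamide | CC(Br)/C=C(C)/C(=O)N(C)OC
F3 | step 3 | racemic (E)-4-chloro-N-methoxy-N,2-dimethylpent-2-enamide | CC(Cl)/C=C(C)/C(=O)N(C)OC
F4 | step 3 | (2E,4R,6S)-N-methoxy-N,2,4,6-tetramethyloct-2-enamide | CC[C@H](C)C[C@@H](C)/C=C(C)/C(=O)N(C)OC
F5 | step 3 | (2E,4R,6S)-1-[(diisobutylalumanyl)oxy]-N-methoxy-N,2,4,6-tetramethyloct-2-en-1-amine | CC[C@H](C)C[C@@H](C)/C=C(C)/C(O[Al](CC(C)C)CC(C)C)N(C)OC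
F6 | step 3 | (2E,4R,6S)-2,4,6-trimethyloct-2-enal | CC[C@H](C)C[C@@H](C)/C=C(C)/C=O
F7 | step 3 | lithium (4E,6R,8S)-1-[methoxy(methyl)amino]-4,6,8-trimethyl-1-oxodec-4-en-3-olate | CC[C@H](C)C[C@@H](C)/C=C(C)/C(O[Li])CC(=O)N(C)OC
F8 | step 3 | (4E,6R,8S)-1-[methoxy(methyl)amino]-4,6,8-trimethyl-1-oxodec-4-en-3-yl methanesulfonate | CC[C@H](C)C[C@@H](C)/C=C(C)/C(OS(C)(=O)=O)CC(=O)N(C)OC
F9 | step 2 | (3E)-2-methyl-1-(trimethylsilyloxy)penta-1,3-diene | C/C=C/C(C)=CO[Si](C)(C)C
F10 | step 2 | racemic (E)-4-chloro-2-methylpent-2-enal | CC(Cl)/C=C(C)/C=O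
F11 | step 2 | lithium (4E)-6-chloro-1-[methoxy(methyl)amino]-4-methyl-1-oxohept-4-en-3-olate | CC(Cl)/C=C(C)/C(O[Li])CC(=O)N(C)OC
F12 | step 2 | (4E)-6-chloro-1-[methoxy(methyl)amino]-4-methyl-1-oxohept-4-en-3-yl methanesulfonate | CC(Cl)/C=C(C)/C(OS(C)(=O)=O)CC(=O)N(C)OC
F13 | step 7 | lithium 8-{4,6-bis[2-(trimethylsilyl)ethoxy]pyridin-3-yl}-1,4-dioxaspiro[4.5]decan-8-olate | C[Si](C)(C)CCOc1cc(OCC[Si](C)(C)C)ncc1C1(O[Li])CCC2(CC1)OCCO2
F14 | step 7 | 5-[8-(triethylsilyloxy)-1,4-dioxaspiro[4.5]decan-8-yl]-2,4-bis[2-(trimethylsilyl)ethoxy]pyridine | C[Si](C)(C)CCOc1cc(OCC[Si](C)(C)C)ncc1C1(O[Si](CC)(CC)CC)CCC2(CC1)OCCO2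
F15 | step 7 | 4-{4,6-bis[2-(trimethylsilyl)ethoxy]pyridin-3-yl}-4-(triethylsilyloxy)cyclohexan-1-one | C[Si](C)(C)CCOc1cc(OCC[Si](C)(C)C)ncc1C1(O[Si](CC)(CC)CC)CCC(=O)CC1
F16 | step 7 | cis-4-{4,6-bis[2-(trimethylsilyl)ethoxy]pyridin-3-yl}-4-(triethylsilyloxy)cyclohexan-1-ol | C[Si](C)(C)CCOc1cc(OCC[Si](C)(C)C)ncc1[C@]1(O[Si](CC)(CC)CC)CC[C@@H](O)CC1
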